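**Strategy**

The route rests on cutting ring C of the upper flavan unit at C3–C4 and O1–C2. In that ring C4 carries two aryl groups and is attached to C4a, next to the oxygen-bearing C8a of ring A, while the C3 oxygen lies cis to the C4 aryl group: exactly what a ring A o-quinone methide gives with a glycolate enolate. One isothiourea-catalysed Michael addition–lactonisation forms both bonds, closes ring C as a cis-dihydrocoumarin and sets C3 and C4. Its precursor joins a 4-benzyloxy-2-hydroxyphenyl carbinol carbon to C6 of 8-bromo-penta-O-benzylcatechin, activated as a p-tolyl sulfone. Reduction, aryl Grignard addition, acid closure to the 2,3-trans chroman and hydrogenolysis complete the synthesis.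

Key step: step 7

**Remarks on the chemistry (assumptions)**

- Ring letters: the upper unit has rings A (resorcinol ring), B (catechol ring) and C (pyran); the lower catechin unit has rings D (phloroglucinol ring), E (catechol ring) and F (pyran). "ArD" means the (2R,3S)-3,5,7-tris(benzyloxy)-2-[3,4-bis(benzyloxy)phenyl]-8-bromochroman-6-yl group.
- The target is read as 4→6 linked, upper unit (2R,3S,4R) with 2,3-trans and 3,4-cis, lower unit (2R,3S).
- A free o-hydroxybenzhydrol does not lose water under mild base. Its hydroxyl is therefore exchanged for p-toluenesulfinate, and the resulting sulfone releases the quinone methide with carbonate.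
- 4-(Benzyloxy)-2-hydroxybenzaldehyde and 4-bromo-1,2-bis(benzyloxy)benzene are taken as purchased; the former is otherwise one selective 4-O-benzylation away from 2,4-dihydroxybenzaldehyde.
- By the usual facial model, (R)-BTM is expected to give the 3S sense; the mirror-image catalyst is equally accessible should the sense prove opposite.

**Route**

Step 1
Reactants: 1 (+)-catechin
Product: 2 penta-O-benzyl-(+)-catechin [(2R,3S)-3,5,7-tris(benzyloxy)-2-[3,4-bis(benzyloxy)phenyl]chroman]
Conditions: NaH (6 equiv), BnBr (6 equiv), DMF, −40 °C → rt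
Reagents that add atoms: benzyl bromide, BrCc1ccccc1
Why: Williamson ether synthesis, in which NaH deprotonates the four phenols and then the C3 alcohol and benzyl bromide alkylates each oxygen as it forms, the low starting temperature keeping the ring E phenoxide from opening ring F and epimerising C2, so both catechin stereocentres are carried through unchanged.

Step 2
Reactants: 2 penta-O-benzyl-(+)-catechin
Product: 3 8-bromo-penta-O-benzylcatechin
Conditions: NBS (1.0 equiv), CH2Cl2, −78 °C → rt
Reagents that add atoms: N-bromosuccinimide, O=C1CCC(=O)N1Br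
Why: Electrophilic aromatic substitution, for which C8 of ring D is the most reactive position of benzylated catechins towards one equivalent of N-bromosuccinimide at low temperature, leaving C6 free.

Step 3
Reactants: 3 8-bromo-penta-O-benzylcatechin
Product: 4 8-bromo-6-iodo-penta-O-benzylcatechin
Conditions: NIS (1.2 equiv), CF3CO2H (10 mol%), CH2Cl2–MeCN, 0 °C → rt
Reagents that add atoms: N-iodosuccinimide, O=C1CCC(=O)N1I
Why: Electrophilic aromatic iodination with acid-activated N-iodosuccinimide, which can only take place at C6 because it is the one remaining position of ring D activated by three oxygen substituents, the catechol rings being far less electron-rich.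

Step 4
Reactants: 5 4-(benzyloxy)-2-hydroxybenzaldehyde
Product: 6 4-(benzyloxy)-2-[(tert-butyldimethylsilyl)oxy]benzaldehyde
Conditions: TBSCl, imidazole, DMF, rt
Reagents that add atoms: tert-butyldimethylsilyl chloride, CC(C)(C)[Si](C)(C)Cl
Why: Imidazole-promoted silylation of the phenol (silyl ether formation), which masks the acidic proton that would otherwise quench the arylmagnesium reagent in step 5.

Step 5
Reactants: 4 8-bromo-6-iodo-penta-O-benzylcatechin; 6 4-(benzyloxy)-2-[(tert-butyldimethylsilyl)oxy]benzaldehyde
Product: 9 5-(benzyloxy)-2-[ArD(hydroxy)methyl]phenol (o-hydroxybenzhydrol; both carbinol epimers), via arylmagnesium chloride 7 (not isolated), via silyl-protected benzhydrol 8 (not isolated)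
Conditions: iPrMgCl·LiCl (1.1 equiv), THF, −30 °C; 6, −30 → 0 °C; Bu4NF (3 equiv), 0 °C → rt; aq NH4Cl
Reagents that add atoms: none
Why: Halogen–magnesium exchange followed by Grignard addition and fluoride desilylation: isopropylmagnesium chloride exchanges the iodide, assisted by its two ortho oxygen atoms, far faster than the bromide, the C6 arylmagnesium adds to the aldehyde, and fluoride removes the silyl group wherever it resides after any oxygen-to-oxygen migration, the new carbinol centre forming as both epimers, which is harmless because it becomes planar in step 7.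

Step 6
Reactants: 9 5-(benzyloxy)-2-[ArD(hydroxy)methyl]phenol
Product: 10 5-(benzyloxy)-2-[ArD(4-methylbenzenesulfonyl)methyl]phenol (p-tolyl sulfone; both epimers)
Conditions: p-TolSO2H (1.5 equiv), CH2Cl2, 0 °C → rt
Reagents that add atoms: p-toluenesulfinic acid, Cc1ccc(cc1)S(=O)O
Why: Acid-promoted SN1 substitution, in which the sulfinic acid ionises the doubly donor-stabilised benzhydrol and the sulfinate is captured at sulfur to give the bench-stable sulfone, a standard base-triggered o-quinone methide precursor, again as both epimers.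

Step 7
Reactants: 10 5-(benzyloxy)-2-[ArD(4-methylbenzenesulfonyl)methyl]phenol; 11 benzyloxyacetic acid
Product: 14 (3S,4R)-3,7-bis(benzyloxy)-4-ArD-chroman-2-one (cis-dihydrocoumarin), via benzyloxyacetic pivalic anhydride 12 (not isolated), via o-quinone methide 13 (not isolated)
Conditions: 11 (1.5 equiv), t-BuCOCl, iPr2NEt, CH2Cl2, 0 °C; (R)-2-phenyl-2,3-dihydrobenzo[d]imidazo[2,1-b]thiazole [(R)-BTM] (10 mol%), −40 °C; then 13 (from 10, Cs2CO3, CH2Cl2, 0 °C, cannulated off the salts), −40 → 0 °C
Reagents that add atoms: none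
Why: Pivaloyl chloride turns 11 into mixed anhydride 12, which N-acylates (R)-BTM, and deprotonation gives the (Z)-ammonium enolate held planar by its 1,5 S···O contact, while carbonate expels sulfinate from the phenoxide of 10 to give the (E)-o-quinone methide 13, whose only electrophilic site is the methide carbon C4; the enolate α-carbon (C3) adds there and the freed ring A phenoxide O1 then attacks the acyl isothiouronium carbonyl C2. The closest known reaction type is the chiral Lewis-base (isothiourea, N-heterocyclic carbene or cinchona amine) catalysed formal [4+2] annulation of o-quinone methides with catalyst-bound C1 enolates to 3,4-dihydrocoumarins. Ring C is closed by this acyl substitution in the 6-exo-trig mode (O1–C2), which also releases the catalyst. C3 is controlled by the catalyst, whose C2 phenyl group blocks one enolate face so that (R)-BTM should deliver 3S, and C4 follows from the relative approach, an endo-type arrangement in which the enolate oxygen and the benzyloxy group lie under the heterodiene and the bulky isothiouronium points away, which for the E methide places the ring D aryl and the C3 benzyloxy group cis (3S,4R). The step needs site selectivity, cis diastereoselectivity and one absolute sense: the site is fixed because the 4→6 link already exists in 10, the E geometry is enforced by the di-ortho-substituted ring D aryl turning away from the carbonyl oxygen, and the remote catechin stereocentres should not override the catalyst. Low temperature and a weak amine base keep the kinetically formed cis lactone from epimerising at C3.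

Step 8
Reactants: 14 (3S,4R)-3,7-bis(benzyloxy)-4-ArD-chroman-2-one
Product: 15 (3S,4R)-3,7-bis(benzyloxy)-4-ArD-chroman-2-ol (lactol; anomeric mixture)
Conditions: iBu2AlH (1.2 equiv), CH2Cl2, −78 °C; aq potassium sodium tartrate
Reagents that add atoms: none
Why: Partial reduction of the aryl lactone to the lactol with iBu2AlH at −78 °C, the aluminium hemiacetal surviving until work-up so that no diol forms, while the aryl bromide, the benzyl ethers and the C3 and C4 centres are untouched.

Step 9
Reactants: 15 (3S,4R)-3,7-bis(benzyloxy)-4-ArD-chroman-2-ol; 16 4-bromo-1,2-bis(benzyloxy)benzene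
Product: 18 (2S,3R)-1-[3,4-bis(benzyloxy)phenyl]-2-(benzyloxy)-3-[4-(benzyloxy)-2-hydroxyphenyl]-3-ArD-propan-1-ol (both C1 epimers), via 3,4-bis(benzyloxy)phenylmagnesium bromide 17 (not isolated)
Conditions: 16 (3.5 equiv), Mg, THF, rt; then 15, THF, −78 → 0 °C
Reagents that add atoms: none
Why: Grignard addition to a lactol through its ring-opened hydroxy aldehyde, the first equivalent deprotonating the lactol and a further one adding to the aldehyde at low temperature before C3 can enolise; chelation by the neighbouring benzyloxy group should favour the (1S) carbinol, but both epimers are carried on because step 10 ionises this centre.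

Step 10
Reactants: 18 (2S,3R)-1-[3,4-bis(benzyloxy)phenyl]-2-(benzyloxy)-3-[4-(benzyloxy)-2-hydroxyphenyl]-3-ArD-propan-1-ol
Product: 19 (2R,3S,4R)-3,7-bis(benzyloxy)-2-[3,4-bis(benzyloxy)phenyl]-4-ArD-chroman
Conditions: p-TsOH·H2O (10 mol%), CH2Cl2, 0 °C → rt
Reagents that add atoms: none
Why: Acid-catalysed SN1 cycloetherification, in which the p-alkoxybenzylic alcohol ionises and the ring A phenol closes O1–C2 through a half-chair that keeps the C2 aryl and C3 benzyloxy groups pseudo-equatorial and the C4 aryl pseudo-axial, so the 2,3-trans (2R) chroman forms and is also the thermodynamically preferred epimer under reversible ionisation.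

Step 11
Reactants: 19 (2R,3S,4R)-3,7-bis(benzyloxy)-2-[3,4-bis(benzyloxy)phenyl]-4-ArD-chroman
Product: 20 fisetinidol-(4β→6)-catechin (target)
Conditions: H2 (1 atm), Pd(OH)2/C, NaHCO3, THF–MeOH–H2O, rt
Reagents that add atoms: none
Why: Heterogeneous palladium-catalysed hydrogenolysis, which cleaves all nine benzyl ethers and the C8 aryl bromide in one operation while the two flavan C2–O1 bonds and the five stereocentres survive, as is usual for benzylated flavan-3-ol oligomers, hydrogencarbonate taking up the hydrogen bromide.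

**Compound list**

1 | (+)-catechin, (2R,3S)-2-(3,4-dihydroxyphenyl)chroman-3,5,7-triol | O[C@H]1Cc2c(O)cc(O)cc2O[C@@H]1c1ccc(O)c(O)c1 | starting material
2 | penta-O-benzyl-(+)-catechin, (2R,3S)-3,5,7-tris(benzyloxy)-2-[3,4-bis(benzyloxy)phenyl]chroman | c5c(OCc9ccccc9)cc6c(c5OCc9ccccc9)C[C@H](OCc9ccccc9)[C@@H](c7ccc(OCc9ccccc9)c(OCc9ccccc9)c7)O6 | intermediate
3 | 8-bromo-penta-O-benzylcatechin (ArD–H) | c5c(OCc9ccccc9)c(Br)c6c(c5OCc9ccccc9)C[C@H](OCc9ccccc9)[C@@H](c7ccc(OCc9ccccc9)c(OCc9ccccc9)c7)O6 | intermediate
4 | 8-bromo-6-iodo-penta-O-benzylcatechin (ArD–I) | Ic5c(OCc9ccccc9)c(Br)c6c(c5OCc9ccccc9)C[C@H](OCc9ccccc9)[C@@H](c7ccc(OCc9ccccc9)c(OCc9ccccc9)c7)O6 | intermediate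
5 | 4-(benzyloxy)-2-hydroxybenzaldehyde | O=Cc1ccc(OCc9ccccc9)cc1O | starting material
6 | 4-(benzyloxy)-2-[(tert-butyldimethylsilyl)oxy]benzaldehyde | O=Cc1ccc(OCc9ccccc9)cc1O[Si](C)(C)C(C)(C)C | intermediate
7 | ArD–MgCl, the C6 arylmagnesium chloride of 8-bromo-penta-O-benzylcatechin | Cl[Mg]c5c(OCc9ccccc9)c(Br)c6c(c5OCc9ccccc9)C[C@H](OCc9ccccc9)[C@@H](c7ccc(OCc9ccccc9)c(OCc9ccccc9)c7)O6 | intermediate (not isolated)
8 | [4-(benzyloxy)-2-(tert-butyldimethylsilyloxy)phenyl](ArD)methanol, present as its chloromagnesium alkoxide, both epimers | OC(c1ccc(OCc9ccccc9)cc1O[Si](C)(C)C(C)(C)C)c5c(OCc9ccccc9)c(Br)c6c(c5OCc9ccccc9)C[C@H](OCc9ccccc9)[C@@H](c7ccc(OCc9ccccc9)c(OCc9ccccc9)c7)O6 | intermediate (not isolated)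
9 | 5-(benzyloxy)-2-[ArD(hydroxy)methyl]phenol, o-hydroxybenzhydrol, both carbinol epimers | OC(c1ccc(OCc9ccccc9)cc1O)c5c(OCc9ccccc9)c(Br)c6c(c5OCc9ccccc9)C[C@H](OCc9ccccc9)[C@@H](c7ccc(OCc9ccccc9)c(OCc9ccccc9)c7)O6 | intermediate
10 | 5-(benzyloxy)-2-[ArD(4-methylbenzenesulfonyl)methyl]phenol, both epimers | Cc1ccc(cc1)S(=O)(=O)C(c1ccc(OCc9ccccc9)cc1O)c5c(OCc9ccccc9)c(Br)c6c(c5OCc9ccccc9)C[C@H](OCc9ccccc9)[C@@H](c7ccc(OCc9ccccc9)c(OCc9ccccc9)c7)O6 | intermediate
11 | benzyloxyacetic acid | OC(=O)COCc1ccccc1 | starting material
12 | benzyloxyacetic pivalic anhydride | CC(C)(C)C(=O)OC(=O)COCc1ccccc1 | intermediate (not isolated)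
13 | (6E)-3-(benzyloxy)-6-(ArD-methylidene)cyclohexa-2,4-dien-1-one, o-quinone methide | O=C1C=C(OCc9ccccc9)C=C/C1=C\c5c(OCc9ccccc9)c(Br)c6c(c5OCc9ccccc9)C[C@H](OCc9ccccc9)[C@@H](c7ccc(OCc9ccccc9)c(OCc9ccccc9)c7)O6 | intermediate (not isolated)
14 | (3S,4R)-3,7-bis(benzyloxy)-4-ArD-chroman-2-one, cis-dihydrocoumarin | C(c9ccccc9)Oc1ccc2c(c1)OC(=O)[C@@H](OCc9ccccc9)[C@H]2c5c(OCc9ccccc9)c(Br)c6c(c5OCc9ccccc9)C[C@H](OCc9ccccc9)[C@@H](c7ccc(OCc9ccccc9)c(OCc9ccccc9)c7)O6 | intermediate
15 | (3S,4R)-3,7-bis(benzyloxy)-4-ArD-chroman-2-ol, lactol, anomeric mixture | C(c9ccccc9)Oc1ccc2c(c1)OC(O)[C@@H](OCc9ccccc9)[C@H]2c5c(OCc9ccccc9)c(Br)c6c(c5OCc9ccccc9)C[C@H](OCc9ccccc9)[C@@H](c7ccc(OCc9ccccc9)c(OCc9ccccc9)c7)O6 | intermediate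
16 | 4-bromo-1,2-bis(benzyloxy)benzene | Brc1ccc(OCc9ccccc9)c(OCc9ccccc9)c1 | starting material
17 | 3,4-bis(benzyloxy)phenylmagnesium bromide | Br[Mg]c1ccc(OCc9ccccc9)c(OCc9ccccc9)c1 | intermediate (not isolated)
18 | (2S,3R)-1-[3,4-bis(benzyloxy)phenyl]-2-(benzyloxy)-3-[4-(benzyloxy)-2-hydroxyphenyl]-3-ArD-propan-1-ol, both C1 epimers | Oc1cc(OCc9ccccc9)ccc1[C@H](c5c(OCc9ccccc9)c(Br)c6c(c5OCc9ccccc9)C[C@H](OCc9ccccc9)[C@@H](c7ccc(OCc9ccccc9)c(OCc9ccccc9)c7)O6)[C@H](OCc9ccccc9)C(O)c1ccc(OCc9ccccc9)c(OCc9ccccc9)c1 | intermediate
19 | (2R,3S,4R)-3,7-bis(benzyloxy)-2-[3,4-bis(benzyloxy)phenyl]-4-ArD-chroman | C(c9ccccc9)Oc1ccc2c(c1)O[C@H](c3ccc(OCc9ccccc9)c(OCc9ccccc9)c3)[C@@H](OCc9ccccc9)[C@H]2c5c(OCc9ccccc9)c(Br)c6c(c5OCc9ccccc9)C[C@H](OCc9ccccc9)[C@@H](c7ccc(OCc9ccccc9)c(OCc9ccccc9)c7)O6 | intermediate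
20 | fisetinidol-(4β→6)-catechin, (2R,3S,4R)-2-(3,4-dihydroxyphenyl)-4-[(2R,3S)-2-(3,4-dihydroxyphenyl)-3,5,7-trihydroxychroman-6-yl]chroman-3,7-diol | Oc1ccc2c(c1)O[C@H](c1ccc(O)c(O)c1)[C@@H](O)[C@H]2c1c(O)cc2c(c1O)C[C@H](O)[C@@H](c1ccc(O)c(O)c1)O2 | target

**Totals**

Total step count: 11. Longest linear sequence: 10 steps (steps 1–3 and 5–11, from 1); step 4 is a one-step side branch.

**Steps most likely to fail, with fallbacks**

Step 7. The enolate may add only slowly to a methide carbon flanked by two ortho benzyloxy groups, so that it self-condenses instead. The two faces, or the endo and exo arrangements, may be poorly distinguished. The cis lactone may also epimerise at C3 under the basic conditions. The fallback replaces catalyst control by a stoichiometric oxazolidinone auxiliary; it sets out from 10 and 11 and comes back at 14. Acid 11 is converted through 12, with lithiated (R)-4-benzyloxazolidin-2-one, into (R)-4-benzyl-3-[(benzyloxy)acetyl]oxazolidin-2-one F1. Its chelated sodium (Z)-enolate (NaN(SiMe3)2, THF, −78 °C) is expected to add to 13, released from 10 with Cs2CO3, on the face away from the auxiliary benzyl group. This would give the open-chain imide phenol (2S,3R)-2-(benzyloxy)-3-[4-(benzyloxy)-2-hydroxyphenyl]-3-ArD-propanoyl oxazolidinone F2, with the future C3 as S. Warming with a catalytic amount of 4-(dimethylamino)pyridine should let the ring A phenoxide attack the exocyclic imide carbonyl, expel the auxiliary and give 14. Any C4 epimer is a diastereomer and would be separated at the stage of F2.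

Step 10. Ring closure through the cation may give incomplete control at C2. The cation may be captured by a ring D benzyl ether oxygen with loss of benzyl, or acid may ionise the C4–ring D bond. The fallback is a stereospecific Mitsunobu cyclodehydration, which sets out from 18 and comes back at 19 and makes no new compound (F0). Step 9 is run under chelation control (aldehyde precomplexed with MgBr2·OEt2 in CH2Cl2) so that the (1S), syn carbinol epimer of 18 predominates. That epimer is closed with PPh3 and diisopropyl azodicarboxylate in THF at 0 °C. The ring A phenol then displaces the activated benzylic oxygen with inversion, which gives the (2R), 2,3-trans chroman 19 without a free cation and without acid.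

Step 5. The halogen–magnesium exchange on the electron-rich ring may be sluggish or touch the bromide. The di-ortho-substituted arylmagnesium may add slowly. The silyl group may migrate to the new alkoxide and release the quinone methide prematurely, which would then take up a second aryl group. The fallback reverses the polarity of the coupling; it sets out from 3 and comes back at 9, bypassing 4 and 6. Vilsmeier–Haack formylation of 3 (POCl3, DMF) at C6, the only activated free position, gives 8-bromo-6-formyl-penta-O-benzylcatechin F3. Purchased 5-(benzyloxy)-2-bromophenol is treated with two equivalents of n-BuLi in THF at −78 °C to give lithium 5-(benzyloxy)-2-lithiophenolate F4. Addition of F4 to F3 and work-up with aqueous NH4Cl gives 9 directly, with no phenol protecting group to remove.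

**Further compounds**

F1 | step 7 | (R)-4-benzyl-3-[(benzyloxy)acetyl]oxazolidin-2-one | O=C(COCc1ccccc1)N1[C@H](Cc2ccccc2)COC1=O
F2 | step 7 | (R)-4-benzyl-3-[(2S,3R)-2-(benzyloxy)-3-[4-(benzyloxy)-2-hydroxyphenyl]-3-ArD-propanoyl]oxazolidin-2-one | Oc1cc(OCc9ccccc9)ccc1[C@H](c5c(OCc9ccccc9)c(Br)c6c(c5OCc9ccccc9)C[C@H](OCc9ccccc9)[C@@H](c7ccc(OCc9ccccc9)c(OCc9ccccc9)c7)O6)[C@H](OCc9ccccc9)C(=O)N1[C@H](Cc2ccccc2)COC1=O
F0 | step 10 | none | none
F3 | step 5 | 8-bromo-6-formyl-penta-O-benzylcatechin (ArD–CHO) | O=Cc5c(OCc9ccccc9)c(Br)c6c(c5OCc9ccccc9)C[C@H](OCc9ccccc9)[C@@H](c7ccc(OCc9ccccc9)c(OCc9ccccc9)c7)O6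
F4 | step 5 | lithium 5-(benzyloxy)-2-lithiophenolate | [Li]Oc1cc(OCc2ccccc2)ccc1[Li]
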